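The synthesis rests on cutting the cis C3=C4 double bond of the 2,2-dimethyl-2H-pyran fused to ring B, which spans the aromatic carbon C4a and the gem-dimethyl carbon C2 attached to the pyran oxygen O1. One ring-closing olefin metathesis between a vinyl group on C4a and the terminal alkene of a 1,1-dimethylallyl ether on O1 forms that bond, closes the pyran and releases ethene. Run last, it delivers the natural product itself. Its precursor is the complete, unprotected depsidone: diprenylated ring A, the seven-membered lactone, and a ring B carrying adjacent vinyl and tertiary allyl ether groups. That depsidone is assembled from a bromoquinone and a silyl-protected diprenyl phloroglucinol ester.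

Key step: step 13

Remark: the para hydroxyl of ring A is silylated only for the fragment union and the carboxyl is carried as a 2-(trimethylsilyl)ethyl ester, so one fluoride treatment frees both before lactonisation and nothing is removed after the metathesis; commercial 3-chloro-3-methylbut-1-yne and dried 2,4,6-trihydroxybenzoic acid serve as building blocks.

Step 1
Reactants: 1 2,5-dimethoxyphenol
Product: 2 2-hydroxy-3,6-dimethoxybenzaldehyde
Conditions: MgCl2, Et3N, (CH2O)n, MeCN, reflux; then dilute aq. HCl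
Reagents that add atoms: paraformaldehyde (formaldehyde), C=O
Why: Magnesium-mediated ortho-formylation (Casnati–Skattebøl reaction), in which the chloromagnesium phenoxide delivers formaldehyde to the only free ortho carbon and a second formaldehyde oxidises the benzylic alkoxide to the aldehyde.

Step 2
Reactants: 2 2-hydroxy-3,6-dimethoxybenzaldehyde
Product: 3 5-bromo-2-hydroxy-3,6-dimethoxybenzaldehyde
Conditions: NBS, MeCN, 0 °C to rt
Reagents that add atoms: N-bromosuccinimide, O=C1CCC(=O)N1Br
Why: Electrophilic aromatic bromination should go to the ring carbon para to the free hydroxyl and ortho to a methoxy group, since the only other CH lies para to the deactivating formyl group.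

Step 3
Reactants: 3 5-bromo-2-hydroxy-3,6-dimethoxybenzaldehyde; 4 3-chloro-3-methylbut-1-yne
Product: 5 5-bromo-3,6-dimethoxy-2-[(2-methylbut-3-yn-2-yl)oxy]benzaldehyde
Conditions: DBU, CuCl2·2H2O (1 mol%), MeCN, 0 °C to rt
Reagents that add atoms: none
Why: Copper-catalysed propargylic etherification of a phenol, in which a copper acetylide/allenylidene intermediate lets the phenoxide take the tertiary chloride to the aryl ether without elimination and tolerates ortho substituents.

Step 4
Reactants: 5 5-bromo-3,6-dimethoxy-2-[(2-methylbut-3-yn-2-yl)oxy]benzaldehyde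
Product: 6 5-bromo-3,6-dimethoxy-2-[(2-methylbut-3-en-2-yl)oxy]benzaldehyde
Conditions: H2 (1 atm), Pd/CaCO3 poisoned with Pb(OAc)2, quinoline, EtOAc, rt
Reagents that add atoms: none
Why: Lindlar semihydrogenation should stop at the alkene because the poisoned palladium surface binds the terminal alkyne much more strongly than the product, and it leaves the aryl bromide and the aldehyde alone.

Step 5
Reactants: 6 5-bromo-3,6-dimethoxy-2-[(2-methylbut-3-en-2-yl)oxy]benzaldehyde
Product: 7 1-bromo-3-ethenyl-2,5-dimethoxy-4-[(2-methylbut-3-en-2-yl)oxy]benzene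
Conditions: Ph3PCH3Br, KOtBu, THF, 0 °C to rt
Reagents that add atoms: methyltriphenylphosphonium bromide, C[P+](c1ccccc1)(c1ccccc1)c1ccccc1.[Br-]
Why: Wittig methylenation with the non-stabilised ylide should convert the hindered aryl aldehyde into the styrene, as the molecule offers no acidic or electrophilic competitor.

Step 6
Reactants: 7 1-bromo-3-ethenyl-2,5-dimethoxy-4-[(2-methylbut-3-en-2-yl)oxy]benzene
Product: 8 5-bromo-3-ethenyl-2-[(2-methylbut-3-en-2-yl)oxy]cyclohexa-2,5-diene-1,4-dione
Conditions: (NH4)2Ce(NO3)6, MeCN/H2O, 0 °C, 15 min; cold extraction, used at once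
Reagents that add atoms: water, O
Why: Oxidative demethylation of a para-dimethoxyarene by tetravalent cerium, a known route to bromo- and vinyl-quinones, should expel both methoxy groups as methanol after water capture, while the short cold contact protects the tertiary allyl ether and the styrene.

Step 7
Reactants: 9 2,4,6-trihydroxybenzoic acid
Product: 10 2-(trimethylsilyl)ethyl 2,4,6-trihydroxybenzoate
Conditions: 2-(trimethylsilyl)ethanol (1.0 equiv), PPh3, DIAD, THF, 0 °C to rt
Reagents that add atoms: 2-(trimethylsilyl)ethanol, C[Si](C)(C)CCO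
Why: Mitsunobu esterification, in which the strongly acidic carboxyl group is alkylated by the alkoxyphosphonium ion of the primary alcohol much faster than the phenols, a chemoselectivity established for unprotected phenolic acids.

Step 8
Reactants: 10 2-(trimethylsilyl)ethyl 2,4,6-trihydroxybenzoate; 11 1-bromo-3-methylbut-2-ene
Product: 12 2-(trimethylsilyl)ethyl 2,4,6-trihydroxy-3,5-bis(3-methylbut-2-en-1-yl)benzoate
Conditions: 11 (2.2 equiv), DBU (2.2 equiv), THF, 0 °C to rt
Reagents that add atoms: none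
Why: Nuclear C-prenylation of an acylphloroglucinol-type phenoxide, whose ambident anion should attack the soft allylic bromide through the two equivalent ring CH carbons; modest efficiency is expected because O-alkylation and geminal dialkylation compete.

Step 9
Reactants: 12 2-(trimethylsilyl)ethyl 2,4,6-trihydroxy-3,5-bis(3-methylbut-2-en-1-yl)benzoate
Product: 13 2-(trimethylsilyl)ethyl 2,6-dihydroxy-3,5-bis(3-methylbut-2-en-1-yl)-4-[(triisopropylsilyl)oxy]benzoate
Conditions: TIPSOTf (1.05 equiv), 2,6-lutidine, CH2Cl2, −78 to 0 °C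
Reagents that add atoms: triisopropylsilyl trifluoromethanesulfonate, CC(C)[Si](OS(=O)(=O)C(F)(F)F)(C(C)C)C(C)C
Why: Selective O-silylation should occur at the C4 hydroxyl because the two ortho hydroxyls are hydrogen-bonded to the ester and much less nucleophilic, and the reactive silyl triflate overcomes the flanking prenyl groups.

Step 10
Reactants: 8 5-bromo-3-ethenyl-2-[(2-methylbut-3-en-2-yl)oxy]cyclohexa-2,5-diene-1,4-dione; 13 2-(trimethylsilyl)ethyl 2,6-dihydroxy-3,5-bis(3-methylbut-2-en-1-yl)-4-[(triisopropylsilyl)oxy]benzoate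
Product: 15 2-(trimethylsilyl)ethyl 2-{3-ethenyl-2,5-dihydroxy-4-[(2-methylbut-3-en-2-yl)oxy]phenoxy}-6-hydroxy-3,5-bis(3-methylbut-2-en-1-yl)-4-[(triisopropylsilyl)oxy]benzoate, via aryloxyquinone 14 (not isolated)
Conditions: K2CO3, DMF, 0 °C, under argon; then aq. Na2S2O4, EtOAc
Reagents that add atoms: none
Why: Addition–elimination (nucleophilic vinylic substitution) on a halo-quinone, in which the phenoxide of the symmetric ring A (its two free hydroxyls are equivalent) attacks the bromine-bearing carbon, the beta position of the carbonyl that the alkoxy group does not deactivate, bromide leaves, and dithionite reduces the aryloxyquinone to the hydroquinone.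

Step 11
Reactants: 15 the hydroquinone diaryl ether of step 10
Product: 16 2-{3-ethenyl-2,5-dihydroxy-4-[(2-methylbut-3-en-2-yl)oxy]phenoxy}-4,6-dihydroxy-3,5-bis(3-methylbut-2-en-1-yl)benzoic acid
Conditions: Bu4NF (6 equiv), THF, 0 °C to rt, under argon; cold dilute aq. HCl to pH 4; crude acid used at once
Reagents that add atoms: none
Why: Fluoride-induced cleavage, in which attack at silicon fragments the 2-(trimethylsilyl)ethyl ester to carboxylate, ethene and fluorotrimethylsilane and also removes the aryl silyl ether, under conditions that leave the tertiary allyl ether and all alkenes untouched.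

Step 12
Reactants: 16 the seco acid of step 11
Product: 17 9-ethenyl-1,3,7-trihydroxy-8-[(2-methylbut-3-en-2-yl)oxy]-2,4-bis(3-methylbut-2-en-1-yl)-11H-dibenzo[b,e][1,4]dioxepin-11-one
Conditions: DCC, CH2Cl2 (0.003 M), 0 °C to rt
Reagents that add atoms: none
Why: Carbodiimide-mediated lactonisation, the standard closure of depsidones from 2-(2-hydroxyaryloxy)benzoic acids, should give the seven-membered lactone because only the hydroxyl ortho to the diaryl ether oxygen can reach the O-acylisourea and high dilution suppresses intermolecular acylation.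

Step 13
Reactants: 17 9-ethenyl-1,3,7-trihydroxy-8-[(2-methylbut-3-en-2-yl)oxy]-2,4-bis(3-methylbut-2-en-1-yl)-11H-dibenzo[b,e][1,4]dioxepin-11-one
Product: 18 garcinisidone E
Conditions: RuCl2(H2IMes)(PCy3)(=CHPh) (second-generation Grubbs catalyst, H2IMes = 1,3-dimesitylimidazolidin-2-ylidene, 5 mol%), CH2Cl2 (0.005 M), 40 °C, under argon
Reagents that add atoms: none
Why: Ring-closing olefin metathesis: the ruthenium benzylidene exchanges onto the monosubstituted styrenyl alkene at C9 (the future C4a), the aryl alkylidene adds [2+2] to the terminal alkene of the 1,1-dimethylallyl ether held ortho to it, and cycloreversion of the ruthenacyclobutane forms the C3=C4 bond and a ruthenium methylidene that carries the chain with loss of ethene. The closest known reaction type is the metathesis of 2-vinylaryl allyl ethers to 2H-chromenes with ruthenium alkylidene catalysts. The six-membered pyran is closed by intramolecular metathesis of two terminal alkenes on adjacent ring atoms, the ring size allows only the cis alkene, and no stereocentre is created. The step needs chemoselectivity for the two monosubstituted alkenes over the two trisubstituted prenyl alkenes, which the much lower metathesis reactivity of trisubstituted alkenes, the ortho relationship of the reacting pair and the gem-dimethyl group should secure at high dilution. The free phenols and the lactone are spectators for this catalyst, so the step should give the natural product directly.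

Compound list
1 | 2,5-dimethoxyphenol | COc1ccc(OC)c(O)c1 | starting material
2 | 2-hydroxy-3,6-dimethoxybenzaldehyde | COc1ccc(OC)c(C=O)c1O | intermediate
3 | 5-bromo-2-hydroxy-3,6-dimethoxybenzaldehyde | COc1cc(Br)c(OC)c(C=O)c1O | intermediate
4 | 3-chloro-3-methylbut-1-yne | CC(C)(Cl)C#C | starting material
5 | 5-bromo-3,6-dimethoxy-2-[(2-methylbut-3-yn-2-yl)oxy]benzaldehyde | COc1cc(Br)c(OC)c(C=O)c1OC(C)(C)C#C | intermediate
6 | 5-bromo-3,6-dimethoxy-2-[(2-methylbut-3-en-2-yl)oxy]benzaldehyde | COc1cc(Br)c(OC)c(C=O)c1OC(C)(C)C=C | intermediate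
7 | 1-bromo-3-ethenyl-2,5-dimethoxy-4-[(2-methylbut-3-en-2-yl)oxy]benzene | COc1cc(Br)c(OC)c(C=C)c1OC(C)(C)C=C | intermediate
8 | 5-bromo-3-ethenyl-2-[(2-methylbut-3-en-2-yl)oxy]cyclohexa-2,5-diene-1,4-dione | C=CC(C)(C)OC1=C(C=C)C(=O)C(Br)=CC1=O | intermediate
9 | 2,4,6-trihydroxybenzoic acid | OC(=O)c1c(O)cc(O)cc1O | starting material
10 | 2-(trimethylsilyl)ethyl 2,4,6-trihydroxybenzoate | C[Si](C)(C)CCOC(=O)c1c(O)cc(O)cc1O | intermediate
11 | 1-bromo-3-methylbut-2-ene | CC(C)=CCBr | starting material
12 | 2-(trimethylsilyl)ethyl 2,4,6-trihydroxy-3,5-bis(3-methylbut-2-en-1-yl)benzoate | C[Si](C)(C)CCOC(=O)c1c(O)c(CC=C(C)C)c(O)c(CC=C(C)C)c1O | intermediate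
13 | 2-(trimethylsilyl)ethyl 2,6-dihydroxy-3,5-bis(3-methylbut-2-en-1-yl)-4-[(triisopropylsilyl)oxy]benzoate | C[Si](C)(C)CCOC(=O)c1c(O)c(CC=C(C)C)c(O[Si](C(C)C)(C(C)C)C(C)C)c(CC=C(C)C)c1O | intermediate
14 | 2-(trimethylsilyl)ethyl 2-({5-ethenyl-4-[(2-methylbut-3-en-2-yl)oxy]-3,6-dioxocyclohexa-1,4-dien-1-yl}oxy)-6-hydroxy-3,5-bis(3-methylbut-2-en-1-yl)-4-[(triisopropylsilyl)oxy]benzoate (aryloxyquinone, not isolated) | C=CC(C)(C)OC1=C(C=C)C(=O)C(Oc2c(CC=C(C)C)c(O[Si](C(C)C)(C(C)C)C(C)C)c(CC=C(C)C)c(O)c2C(=O)OCC[Si](C)(C)C)=CC1=O | intermediate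
15 | 2-(trimethylsilyl)ethyl 2-{3-ethenyl-2,5-dihydroxy-4-[(2-methylbut-3-en-2-yl)oxy]phenoxy}-6-hydroxy-3,5-bis(3-methylbut-2-en-1-yl)-4-[(triisopropylsilyl)oxy]benzoate | C=CC(C)(C)Oc1c(C=C)c(O)c(Oc2c(CC=C(C)C)c(O[Si](C(C)C)(C(C)C)C(C)C)c(CC=C(C)C)c(O)c2C(=O)OCC[Si](C)(C)C)cc1O | intermediate
16 | 2-{3-ethenyl-2,5-dihydroxy-4-[(2-methylbut-3-en-2-yl)oxy]phenoxy}-4,6-dihydroxy-3,5-bis(3-methylbut-2-en-1-yl)benzoic acid | C=CC(C)(C)Oc1c(C=C)c(O)c(Oc2c(CC=C(C)C)c(O)c(CC=C(C)C)c(O)c2C(=O)O)cc1O | intermediate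
17 | 9-ethenyl-1,3,7-trihydroxy-8-[(2-methylbut-3-en-2-yl)oxy]-2,4-bis(3-methylbut-2-en-1-yl)-11H-dibenzo[b,e][1,4]dioxepin-11-one (O5 is the diaryl ether oxygen, O10–C11 the lactone) | CC(C)=CCc1c(O)c(CC=C(C)C)c2c(c1O)C(=O)Oc1c(cc(O)c(OC(C)(C)C=C)c1C=C)O2 | intermediate
18 | garcinisidone E: depsidone 17 in which O8 and C9 are bridged by C(CH3)2–CH=CH, giving a 2,2-dimethyl-2H-pyran with a cis ring alkene; hydroxyls at C1, C3 and C7, prenyl groups at C2 and C4; no stereocentre | CC(C)=CCc1c(O)c(CC=C(C)C)c2c(c1O)C(=O)Oc1c(cc(O)c3c1C=CC(C)(C)O3)O2 | target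

Total step count: 13. Longest linear sequence: 10 steps (steps 1–6, then 10–13); steps 7–9 build the ring A branch.

Steps most likely to fail

Step 10. Electron transfer from the electron-rich phenoxide to the bromoquinone, [4+2] self-condensation of the vinylquinone, or attack at the vinyl terminus may outrun the slow attack of the hindered, hydrogen-bonded phenoxide at the bromine-bearing carbon. The fallback sets out from compound 2 and comes back at compound 15. It replaces the substitution by an oxidative conjugate addition to a bromine-free, less oxidising quinone. Without the bromination, 2 and 4 (DBU, CuCl2·2H2O) should give 3,6-dimethoxy-2-[(2-methylbut-3-yn-2-yl)oxy]benzaldehyde F1. Semihydrogenation should give 3,6-dimethoxy-2-[(2-methylbut-3-en-2-yl)oxy]benzaldehyde F2, Wittig methylenation 2-ethenyl-1,4-dimethoxy-3-[(2-methylbut-3-en-2-yl)oxy]benzene F3, and (NH4)2Ce(NO3)6 oxidation 2-ethenyl-3-[(2-methylbut-3-en-2-yl)oxy]cyclohexa-2,5-diene-1,4-dione F4. The phenoxide of 13 (K2CO3, MeCN, 0 °C) should add in conjugate fashion to the unsubstituted ring carbon para to the alkoxy-bearing carbon, the beta position of the carbonyl that the alkoxy group does not deactivate. With Ag2O present the adduct is drawn on to aryloxyquinone 14, and the dithionite work-up rejoins the route at 15.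

Step 6. Acid-promoted ionisation of the tertiary allyl ether, oxidation of the styrene by tetravalent cerium, or a [3,3] shift of the allyl group in the quinone may erode the material before the union. The fallback sets out from compound 5 and comes back at compound 15. It carries the ether as the far less ionisable tertiary propargyl ether through oxidation and union and semihydrogenates afterwards. Wittig methylenation of 5 should give 1-bromo-3-ethenyl-2,5-dimethoxy-4-[(2-methylbut-3-yn-2-yl)oxy]benzene F5, and (NH4)2Ce(NO3)6 oxidation 5-bromo-3-ethenyl-2-[(2-methylbut-3-yn-2-yl)oxy]cyclohexa-2,5-diene-1,4-dione F6. Substitution by the phenoxide of 13 (K2CO3, DMF, 0 °C) should give 2-(trimethylsilyl)ethyl 2-({5-ethenyl-4-[(2-methylbut-3-yn-2-yl)oxy]-3,6-dioxocyclohexa-1,4-dien-1-yl}oxy)-6-hydroxy-3,5-bis(3-methylbut-2-en-1-yl)-4-[(triisopropylsilyl)oxy]benzoate F7 (not isolated). Dithionite work-up should give 2-(trimethylsilyl)ethyl 2-{3-ethenyl-2,5-dihydroxy-4-[(2-methylbut-3-yn-2-yl)oxy]phenoxy}-6-hydroxy-3,5-bis(3-methylbut-2-en-1-yl)-4-[(triisopropylsilyl)oxy]benzoate F8. Hydrogenation of F8 over Pd/CaCO3 poisoned with Pb(OAc)2 with quinoline, stopped after one equivalent of H2, returns to 15.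

Step 13. Binding of ruthenium by the phenol-rich substrate, double-bond migration caused by ruthenium hydrides, or engagement of a prenyl group with loss of isobutene may slow or divert the closure. The fallback sets out from compound 7 and comes back at compound 18. It moves the ring closure to the simple arene, so every later step handles a robust chromene instead of the vinyl and tertiary allyl ether pair. Metathesis of 7 with the same catalyst should give 6-bromo-5,8-dimethoxy-2,2-dimethyl-2H-chromene F9, and (NH4)2Ce(NO3)6 oxidation 6-bromo-2,2-dimethyl-2H-chromene-5,8-dione F10. Substitution by the phenoxide of 13 should give 2-(trimethylsilyl)ethyl 2-[(2,2-dimethyl-5,8-dioxo-5,8-dihydro-2H-chromen-6-yl)oxy]-6-hydroxy-3,5-bis(3-methylbut-2-en-1-yl)-4-[(triisopropylsilyl)oxy]benzoate F11 (not isolated). Dithionite work-up should give 2-(trimethylsilyl)ethyl 2-[(5,8-dihydroxy-2,2-dimethyl-2H-chromen-6-yl)oxy]-6-hydroxy-3,5-bis(3-methylbut-2-en-1-yl)-4-[(triisopropylsilyl)oxy]benzoate F12. Bu4NF should give 2-[(5,8-dihydroxy-2,2-dimethyl-2H-chromen-6-yl)oxy]-4,6-dihydroxy-3,5-bis(3-methylbut-2-en-1-yl)benzoic acid F13, and DCC lactonisation at high dilution gives 18.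

Further compounds
F1 | step 10 | 3,6-dimethoxy-2-[(2-methylbut-3-yn-2-yl)oxy]benzaldehyde | COc1ccc(OC)c(C=O)c1OC(C)(C)C#C
F2 | step 10 | 3,6-dimethoxy-2-[(2-methylbut-3-en-2-yl)oxy]benzaldehyde | COc1ccc(OC)c(C=O)c1OC(C)(C)C=C
F3 | step 10 | 2-ethenyl-1,4-dimethoxy-3-[(2-methylbut-3-en-2-yl)oxy]benzene | COc1ccc(OC)c(C=C)c1OC(C)(C)C=C
F4 | step 10 | 2-ethenyl-3-[(2-methylbut-3-en-2-yl)oxy]cyclohexa-2,5-diene-1,4-dione | C=CC(C)(C)OC1=C(C=C)C(=O)C=CC1=O
F5 | step 6 | 1-bromo-3-ethenyl-2,5-dimethoxy-4-[(2-methylbut-3-yn-2-yl)oxy]benzene | COc1cc(Br)c(OC)c(C=C)c1OC(C)(C)C#C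
F6 | step 6 | 5-bromo-3-ethenyl-2-[(2-methylbut-3-yn-2-yl)oxy]cyclohexa-2,5-diene-1,4-dione | C#CC(C)(C)OC1=C(C=C)C(=O)C(Br)=CC1=O
F7 | step 6 | 2-(trimethylsilyl)ethyl 2-({5-ethenyl-4-[(2-methylbut-3-yn-2-yl)oxy]-3,6-dioxocyclohexa-1,4-dien-1-yl}oxy)-6-hydroxy-3,5-bis(3-methylbut-2-en-1-yl)-4-[(triisopropylsilyl)oxy]benzoate | C#CC(C)(C)OC1=C(C=C)C(=O)C(Oc2c(CC=C(C)C)c(O[Si](C(C)C)(C(C)C)C(C)C)c(CC=C(C)C)c(O)c2C(=O)OCC[Si](C)(C)C)=CC1=O
F8 | step 6 | 2-(trimethylsilyl)ethyl 2-{3-ethenyl-2,5-dihydroxy-4-[(2-methylbut-3-yn-2-yl)oxy]phenoxy}-6-hydroxy-3,5-bis(3-methylbut-2-en-1-yl)-4-[(triisopropylsilyl)oxy]benzoate | C#CC(C)(C)Oc1c(C=C)c(O)c(Oc2c(CC=C(C)C)c(O[Si](C(C)C)(C(C)C)C(C)C)c(CC=C(C)C)c(O)c2C(=O)OCC[Si](C)(C)C)cc1O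
F9 | step 13 | 6-bromo-5,8-dimethoxy-2,2-dimethyl-2H-chromene | CC1(C)C=Cc2c(OC)c(Br)cc(OC)c2O1
F10 | step 13 | 6-bromo-2,2-dimethyl-2H-chromene-5,8-dione | CC1(C)C=CC2=C(O1)C(=O)C=C(Br)C2=O
F11 | step 13 | 2-(trimethylsilyl)ethyl 2-[(2,2-dimethyl-5,8-dioxo-5,8-dihydro-2H-chromen-6-yl)oxy]-6-hydroxy-3,5-bis(3-methylbut-2-en-1-yl)-4-[(triisopropylsilyl)oxy]benzoate | CC1(C)C=CC2=C(O1)C(=O)C=C(Oc3c(CC=C(C)C)c(O[Si](C(C)C)(C(C)C)C(C)C)c(CC=C(C)C)c(O)c3C(=O)OCC[Si](C)(C)C)C2=O
F12 | step 13 | 2-(trimethylsilyl)ethyl 2-[(5,8-dihydroxy-2,2-dimethyl-2H-chromen-6-yl)oxy]-6-hydroxy-3,5-bis(3-methylbut-2-en-1-yl)-4-[(triisopropylsilyl)oxy]benzoate | CC1(C)C=Cc2c(O)c(Oc3c(CC=C(C)C)c(O[Si](C(C)C)(C(C)C)C(C)C)c(CC=C(C)C)c(O)c3C(=O)OCC[Si](C)(C)C)cc(O)c2O1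
F13 | step 13 | 2-[(5,8-dihydroxy-2,2-dimethyl-2H-chromen-6-yl)oxy]-4,6-dihydroxy-3,5-bis(3-methylbut-2-en-1-yl)benzoic acid | CC1(C)C=Cc2c(O)c(Oc3c(CC=C(C)C)c(O)c(CC=C(C)C)c(O)c3C(=O)O)cc(O)c2O1
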